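Remark on the chemistry assumed throughout: positions are given in labdane numbering (C1–C20; C17 = methyl on C8, C20 = methyl on C10), β is the face of the C10 methyl, and the SMILES is read as 5S,7S,8R,9R,10S, i.e. 7β-OAc (equatorial), 8β-OH (axial), 8α-CH3.

## Structural features

The target is a labdane: a trans-fused decalin in which ring A (C1–C5, C10) carries only the C4 gem-dimethyl group and ring B (C5–C10) carries every heteroatom of the bicycle. Five stereocentres are contiguous, C5–C10–C9–C8–C7: C10 is quaternary (axial methyl), C9 bears the equatorial six-carbon chain ending in an E trisubstituted allylic alcohol (C13=C14, C15–OH), C8 is a tertiary carbinol with an axial 8β-hydroxyl syn to the C10 methyl and an equatorial methyl, and C7 bears an equatorial acetate cis to the C8 hydroxyl. Fragile elements are the secondary acetate next to a free tertiary alcohol (acyl shift, hydrolysis), the tertiary alcohol itself (ionisation, dehydration) and the allylic alcohol with its trisubstituted alkene (acid, electrophilic oxidants, hydrogenation). The real difficulty is twofold: the C8 oxygen sits on the hindered β face, which alkene oxidation and anti addition across a C7=C8 or C8=C9 bond do not reach, and the quaternary C10 with its neighbours C5 and C9 must be set in absolute terms on a ring A that offers no functional handle. The key step exploits the 1,3 relation between the C8 oxygen and the fully substituted C10 across C9: with oxygen in the place of C9, ring B is a tetrahydropyran (O, C8, C7, C6, C5, C10) derived from a δ-lactone, C9 is an exocyclic alkylidene carbon that brings the whole side chain, and C10 is a tertiary alkyl–oxygen carbon able to ionise. Exchange of that ring oxygen for C9 then creates the C9–C10 bond, carbocyclic ring B and the C8 carbonyl at once, and the C8 ketone is what later lets C17 enter equatorially and the C7 oxygen enter by inversion.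

## Logic of the disconnections

22 ⇒ 21. The O–Si bond on the C15 oxygen is added. The primary allylic hydroxyl has to be masked through Lewis-acid, enolate and organometallic steps. No skeletal gain. The forward step must remove silicon without an alkoxide that could move the acetate.

21 ⇒ 20. The C8–C17 bond is cut. An axial hydroxyl syn to the C10 methyl cannot be delivered by an oxidant, but it results automatically if the methyl group is the incoming partner, because the axial trajectory at C8 is blocked. The gain is loss of the C8 stereocentre and a carbonyl that activates C7. The forward step needs a ketone-selective, non-basic methyl donor that spares the acetate.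

20 ⇒ 19 ⇒ 17. The C7–O bond is cut by way of a C7–Br bond. C7 is the unhindered α-methylene of the C8 ketone, an electrophile enters it axially from the α face, and SN2 inversion then gives the equatorial β oxygen. The gain is loss of the C7 stereocentre and of the acetate. The forward steps need enolisation away from C9 and clean inversion.

17 ⇒ 16 (key). The C9–C10 bond is cut and the C8 oxygen is joined to C10, so carbocyclic ring B becomes a tetrahydropyran with C9 outside the ring as an alkylidene carbon. C10 can carry positive charge and the carbonyl oxygen is 1,3 to it, so the C9–C10 bond is the product of a 1,3 shift from oxygen to carbon. The gain is large: C10 needs no defined configuration in 16, C9 is sp2, ring B is a lactone derivative, and the side chain is one alkylidene unit. The forward step must ionise a tertiary C–O bond without protons and collapse through carbon with trans ring fusion, leaving C5 untouched.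

16 ⇒ 9 + 15. The C8=C9 double bond is cut. This is the most convergent place to join the chain, since all seven chain carbons arrive in one piece on a C12 bicyclic lactone. The forward step is an ester alkylidenation that must tolerate the tertiary alkoxy group; its double-bond geometry is not critical because C9 is epimerisable after the key step.

9 ⇒ 7 ⇒ 5 ⇒ 4. The lactone C8–O acyl bond is traced to a 1,5-diol by oxidation level, the C8 hydroxyl to the terminal alkene of an allyl group, and the C10–C20 bond is cut to a C10 ketone. This leaves a monocyclic ketone with one stereocentre, C5. The methyl addition must not enolise the ketone; its facial selectivity is irrelevant.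

4 ⇒ 3 ⇒ 1. The C5–C6 bond (allyl) and one C4–methyl bond are cut. C5 is the only stereocentre in the route that a chiral reagent has to set; conjugate methyl addition fixes the enolate regiochemistry on the hindered side. The demand is an enantioselective allylation that forms an α-tertiary centre next to a quaternary carbon.

15 ⇒ 13 ⇒ 11 ⇒ 10. The two C–Br bonds on C9 go back to an aldehyde, and the aldehyde to cleavage of the distal isopropylidene of 10. The E geometry of C13=C14 and the C15 oxygen are bought with 10. The demand is oxidation of the distal alkene only.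

## Other disconnections considered

Alternative 1: Cut C4–C5 and C9–C10 of both rings at once. The forward key step is a catalyst-controlled, proton-initiated cation–olefin bicyclisation of geranylgeranyl acetate A1 to labda-7,13-dienyl acetate A2, followed by Woodward cis-hydroxylation of the C7=C8 bond from the β face. This is the first plan that comes to mind. It is not preferred for three reasons. The absolute configuration would rest on enantioselective protonation of an unfunctionalised trisubstituted alkene in a cascade terminated by another alkene, the weakest case for chiral Brønsted-acid control. Termination by proton loss gives double-bond regioisomers of A2. The anti addition inherent in cationic termination can only give the 8α-oxygen series, so C7 and C8 must be rebuilt afterwards by an iodoacetoxylation that also has to distinguish the ring alkene from the C13=C14 alkene.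

Alternative 2: Cut C9–C10 by a pericyclic route. The forward key step is E-to-Z photoisomerisation of the ionone-type dienone A3, enolisation towards C9 and oxyanion-accelerated 6π-electrocyclisation of the cross-conjugated trienolate to the bicyclic enone A4. All twenty skeletal carbons except C17 are in place after one aldol condensation, and C9 would be epimerisable. However, the triene is achiral and carries no stereocentre that could bias the disrotatory sense, so C10 would form as a racemate; an asymmetric electrocyclisation of this substrate class has no basis. The Z-dienone also closes reversibly through oxygen to a 2H-pyran and can undergo hydrogen shifts. The chosen plan forms the same bond but takes its absolute configuration from a C5 centre set beforehand.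

Alternative 3: Cut C7–C8. The forward key step is a SmI2 ketyl–aldehyde (pinacol) cyclisation of the 7,8-seco keto aldehyde A5, which should give the cis-7β,8β-diol directly through a chair with the C8 methyl equatorial. It is attractive for C7 and C8, but it moves the burden to A5: its C5/C10/C9 triad sits on a ring A with no handle, C5 would have to be set on an open chain between two quaternary carbons, and C9 is an α-keto centre that cannot be corrected once the ring is closed. The step count would exceed that of the chosen plan.

Key step: step 10

## Route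

Step 1
Reactants: 1 3-methylcyclohex-2-en-1-one
Product: 3 allyl 3,3-dimethylcyclohex-1-en-1-yl carbonate, via magnesium enolate 2 (not isolated)
Conditions: MeMgBr, CuI (5 mol %), THF, −20 °C; then allyl chloroformate, −78 → 0 °C
Reagents that add atoms: methylmagnesium bromide C[Mg]Br; allyl chloroformate C=CCOC(Cl)=O
Why: Copper-catalysed conjugate addition of the Grignard reagent gives the regiodefined enolate 2, whose α-carbon next to the new gem-dimethyl group is hindered, so the chloroformate should acylate on oxygen; no stereocentre is formed.

Step 2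
Reactants: 3 allyl 3,3-dimethylcyclohex-1-en-1-yl carbonate
Product: 4 (2S)-3,3-dimethyl-2-(prop-2-en-1-yl)cyclohexan-1-one
Conditions: Pd2(dba)3·CHCl3 (2.5 mol %), (R,R)-N,N′-(9,10-dihydro-9,10-ethanoanthracene-11,12-diyl)bis[2-(diphenylphosphino)benzamide] (6 mol %; the antipode if the facial sense is opposite), 1,4-dioxane, 23 °C
Reagents that add atoms: none
Why: Decarboxylative asymmetric allylic alkylation (Tsuji–Trost type): zerovalent palladium ionises the carbonate, CO2 is lost, and the chiral ligand selects the enolate face, setting C5 (S); the neutral medium should not enolise the α-tertiary ketone.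

Step 3
Reactants: 4 (2S)-3,3-dimethyl-2-(prop-2-en-1-yl)cyclohexan-1-one
Product: 5 (2S)-1,3,3-trimethyl-2-(prop-2-en-1-yl)cyclohexan-1-ol (both C1 epimers)
Conditions: MeLi, CeCl3, THF, −78 °C
Reagents that add atoms: methyllithium [Li]C
Why: Organocerium 1,2-addition is used because the non-basic reagent should not enolise, and so not racemise, the α-tertiary ketone; either configuration at the new carbinol carbon (C10) is acceptable because this centre is ionised in step 10.

Step 4
Reactants: 5 (2S)-1,3,3-trimethyl-2-(prop-2-en-1-yl)cyclohexan-1-ol
Product: 7 (2S)-2-(3-hydroxypropyl)-1,3,3-trimethylcyclohexan-1-ol, via alkylborane 6 (not isolated)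
Conditions: 9-BBN, THF, 0 → 25 °C; then NaOH, H2O2, 0 °C
Reagents that add atoms: hydrogen peroxide OO
Why: Anti-Markovnikov hydroboration–oxidation of the only alkene places the hydroxyl on the terminal carbon (C8); no stereocentre is formed.

Step 5
Reactants: 7 (2S)-2-(3-hydroxypropyl)-1,3,3-trimethylcyclohexan-1-ol
Product: 9 (4aS)-5,5,8a-trimethyloctahydro-2H-chromen-2-one (both C8a epimers), via lactol 8 (not isolated)
Conditions: TEMPO (10 mol %), PhI(OAc)2, CH2Cl2, 25 °C
Reagents that add atoms: none
Why: Oxoammonium oxidation of the primary alcohol; the aldehyde is trapped by the tertiary hydroxyl as lactol 8, which is oxidised on to the δ-lactone under neutral conditions that should not ionise the tertiary C–O bond.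

Step 6
Reactants: 10 geraniol
Product: 11 tert-butyl{[(2E)-3,7-dimethylocta-2,6-dien-1-yl]oxy}diphenylsilane
Conditions: TBDPSCl, imidazole, DMF, 0 → 25 °C
Reagents that add atoms: tert-butyl(chloro)diphenylsilane CC(C)(C)[Si](Cl)(c1ccccc1)c1ccccc1
Why: Standard silylation of the primary allylic alcohol; the bulky silyl ether should survive steps 7–13 and shield the neighbouring alkene.

Step 7
Reactants: 11 tert-butyl{[(2E)-3,7-dimethylocta-2,6-dien-1-yl]oxy}diphenylsilane
Product: 13 (4E)-6-[(tert-butyldiphenylsilyl)oxy]-4-methylhex-4-enal, via epoxide 12 (not isolated)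
Conditions: mCPBA, NaHCO3, CH2Cl2, −20 °C; then H5IO6, THF–H2O, 0 °C
Reagents that add atoms: 3-chloroperoxybenzoic acid OOC(=O)c1cccc(Cl)c1
Why: Prilezhaev epoxidation should select the electron-rich distal alkene over the one deactivated by the allylic silyloxy group; periodic acid then opens and cleaves the epoxide (glycol cleavage), leaving the E alkene intact.

Step 8
Reactants: 13 (4E)-6-[(tert-butyldiphenylsilyl)oxy]-4-methylhex-4-enal
Product: 15 tert-butyl{[(2E)-6,6-dibromo-3-methylhex-2-en-1-yl]oxy}diphenylsilane, via hydrazone 14 (not isolated)
Conditions: N2H4·H2O, MeOH, 0 °C; then CuBr2, LiOtBu, THF, 25 °C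
Reagents that add atoms: copper dibromide Br[Cu]Br
Why: Hydrazone formation followed by copper-mediated oxidative bromination with loss of N2 converts the aldehyde carbon into the CHBr2 group needed in step 9; the trisubstituted alkene should not react.

Step 9
Reactants: 9 (4aS)-5,5,8a-trimethyloctahydro-2H-chromen-2-one; 15 tert-butyl{[(2E)-6,6-dibromo-3-methylhex-2-en-1-yl]oxy}diphenylsilane
Product: 16 (2Z,4aS)-2-{(4E)-6-[(tert-butyldiphenylsilyl)oxy]-4-methylhex-4-en-1-ylidene}-5,5,8a-trimethyloctahydro-2H-chromene (both C8a epimers)
Conditions: TiCl4, TMEDA, Zn, PbCl2 (cat.), THF, 25 °C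
Reagents that add atoms: none
Why: Takai–Utimoto alkylidenation of an ester carbonyl: the low-valent titanium–zinc system turns the CHBr2 carbon into an alkylidene donor that olefinates the lactone C=O, normally giving the Z enol ether (chain cis to the ring oxygen). This joins the whole side chain and makes its first carbon the future C9.

Step 10
Reactants: 16 (2Z,4aS)-2-{(4E)-6-[(tert-butyldiphenylsilyl)oxy]-4-methylhex-4-en-1-ylidene}-5,5,8a-trimethyloctahydro-2H-chromene
Product: 17 (1R,4aS,8aS)-1-{(3E)-5-[(tert-butyldiphenylsilyl)oxy]-3-methylpent-3-en-1-yl}-5,5,8a-trimethyloctahydronaphthalen-2(1H)-one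
Conditions: Me2AlCl, CH2Cl2, −78 → −20 °C; aq. Rochelle salt
Reagents that add atoms: none
Why: Proposed new method: Me2AlCl binds the ring oxygen and heterolyses the tertiary C10–O bond, giving a zwitterion made of the ring-A tertiary cation at C10 and a Z aluminium enolate (oxygen on C8, C9 nucleophilic) still tethered through C5–C6–C7; C9 then attacks C10, so the ring oxygen is exchanged for carbon and becomes the C8 ketone oxygen. The closest known reaction types are the Petasis–Ferrier rearrangement of cyclic enol acetals, the Lewis-acid 1,3 shifts from oxygen to carbon of 2-alkylidenetetrahydropyrans that ionise to oxocarbenium, allyl or cobalt-complexed propargyl cations, and the SN1 α-tert-alkylation of enol silanes; the untested element is that the cation here is a simple tertiary alkyl cation. Ring B closes in a 6-(enolendo) mode onto the trigonal cation through a chair transition state. C10 is planar in the zwitterion, so both C10 epimers of 16 should converge; the resident C5 centre holds the tether equatorial on ring A and chair closure puts the C10 methyl axial, i.e. trans ring fusion, as in acid closures of monocyclic ring-A cations. C9 is set by the Z enolate geometry (chain anti to C7, hence equatorial, 9β) and, being α to the new ketone, is also the thermodynamic epimer. The step needs C–C bond formation to outrun proton loss from the cation: recombination through oxygen only regenerates 16, C–C bonding is irreversible because a C=O bond is gained, and the aprotic methylaluminium reagent scavenges protons, so C5 should not be scrambled by elimination and reprotonation. The side-chain alkene and silyl ether are remote and weakly basic and should not compete.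

Step 11
Reactants: 17 (1R,4aS,8aS)-1-{(3E)-5-[(tert-butyldiphenylsilyl)oxy]-3-methylpent-3-en-1-yl}-5,5,8a-trimethyloctahydronaphthalen-2(1H)-one
Product: 19 (1R,3R,4aS,8aS)-3-bromo-1-{(3E)-5-[(tert-butyldiphenylsilyl)oxy]-3-methylpent-3-en-1-yl}-5,5,8a-trimethyloctahydronaphthalen-2(1H)-one, via silyl enol ether 18 (not isolated)
Conditions: LDA, TMSCl, THF, −78 °C; then NBS, −78 °C
Reagents that add atoms: N-bromosuccinimide BrN1C(=O)CCC1=O
Why: Kinetic deprotonation should occur at the C7 methylene and not at the hindered C9–H; bromination of the enol silane follows the axial trajectory on the open α face and gives the 7α (axial) bromide.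

Step 12
Reactants: 19 (1R,3R,4aS,8aS)-3-bromo-1-{(3E)-5-[(tert-butyldiphenylsilyl)oxy]-3-methylpent-3-en-1-yl}-5,5,8a-trimethyloctahydronaphthalen-2(1H)-one
Product: 20 (2S,4R,4aS,8aS)-4-{(3E)-5-[(tert-butyldiphenylsilyl)oxy]-3-methylpent-3-en-1-yl}-4a,8,8-trimethyl-3-oxodecahydronaphthalen-2-yl acetate
Conditions: Bu4NOAc, acetone, 25 °C
Reagents that add atoms: tetrabutylammonium acetate CC(=O)[O-].CCCC[N+](CCCC)(CCCC)CCCC
Why: SN2 displacement of the carbonyl-activated axial bromide by acetate with inversion places the acetate 7β (equatorial); a soluble, weakly basic acetate source limits enolisation and elimination.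

Step 13
Reactants: 20 (2S,4R,4aS,8aS)-4-{(3E)-5-[(tert-butyldiphenylsilyl)oxy]-3-methylpent-3-en-1-yl}-4a,8,8-trimethyl-3-oxodecahydronaphthalen-2-yl acetate
Product: 21 (2S,3R,4R,4aS,8aS)-4-{(3E)-5-[(tert-butyldiphenylsilyl)oxy]-3-methylpent-3-en-1-yl}-3-hydroxy-3,4a,8,8-tetramethyldecahydronaphthalen-2-yl acetate
Conditions: MeLi, CeCl3, THF, −78 °C; AcOH quench at −78 °C
Reagents that add atoms: methyllithium [Li]C
Why: Organocerium addition is chemoselective for the ketone over the acetate and does not enolise; the axial β trajectory at C8 is blocked by the syn-axial C10 methyl, so the methyl group enters equatorially from the α face and the new hydroxyl is axial (8β), cis to the 7β-acetate.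

Step 14
Reactants: 21 (2S,3R,4R,4aS,8aS)-4-{(3E)-5-[(tert-butyldiphenylsilyl)oxy]-3-methylpent-3-en-1-yl}-3-hydroxy-3,4a,8,8-tetramethyldecahydronaphthalen-2-yl acetate
Product: 22 (2S,3R,4R,4aS,8aS)-3-hydroxy-4-[(3E)-5-hydroxy-3-methylpent-3-en-1-yl]-3,4a,8,8-tetramethyldecahydronaphthalen-2-yl acetate (target)
Conditions: TBAF, AcOH, THF, 25 °C
Reagents that add atoms: none
Why: Fluoride-mediated desilylation buffered with acetic acid, so that no free alkoxide is present that could shift or cleave the secondary acetate.

## Compound list

1 | 3-methylcyclohex-2-en-1-one | CC1=CC(=O)CCC1 | starting material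
2 | bromomagnesium 3,3-dimethylcyclohex-1-en-1-olate | CC1(C)C=C(O[Mg]Br)CCC1 | intermediate (not isolated)
3 | allyl 3,3-dimethylcyclohex-1-en-1-yl carbonate | C=CCOC(=O)OC1=CC(C)(C)CCC1 | intermediate
4 | (2S)-3,3-dimethyl-2-(prop-2-en-1-yl)cyclohexan-1-one | C=CC[C@H]1C(C)(C)CCCC1=O | intermediate
5 | (2S)-1,3,3-trimethyl-2-(prop-2-en-1-yl)cyclohexan-1-ol (C1 epimers) | C=CC[C@H]1C(C)(C)CCCC1(C)O | intermediate
6 | 9-{3-[(1S)-2-hydroxy-2,6,6-trimethylcyclohexyl]propyl}-9-borabicyclo[3.3.1]nonane | C(CC[C@H]1C(C)(C)CCCC1(C)O)B2C3CCCC2CCC3 | intermediate (not isolated)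
7 | (2S)-2-(3-hydroxypropyl)-1,3,3-trimethylcyclohexan-1-ol (C1 epimers) | OCCC[C@H]1C(C)(C)CCCC1(C)O | intermediate
8 | (4aS)-5,5,8a-trimethyloctahydro-2H-chromen-2-ol | OC1CC[C@H]2C(C)(C)CCCC2(C)O1 | intermediate (not isolated)
9 | (4aS)-5,5,8a-trimethyloctahydro-2H-chromen-2-one (C8a epimers) | O=C1CC[C@H]2C(C)(C)CCCC2(C)O1 | intermediate
10 | geraniol, (2E)-3,7-dimethylocta-2,6-dien-1-ol | CC(C)=CCC/C(C)=C/CO | starting material
11 | tert-butyl{[(2E)-3,7-dimethylocta-2,6-dien-1-yl]oxy}diphenylsilane | CC(C)=CCC/C(C)=C/CO[Si](c1ccccc1)(c1ccccc1)C(C)(C)C | intermediate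
12 | tert-butyl{[(2E)-5-(3,3-dimethyloxiran-2-yl)-3-methylpent-2-en-1-yl]oxy}diphenylsilane | CC1(C)OC1CC/C(C)=C/CO[Si](c1ccccc1)(c1ccccc1)C(C)(C)C | intermediate (not isolated)
13 | (4E)-6-[(tert-butyldiphenylsilyl)oxy]-4-methylhex-4-enal | O=CCC/C(C)=C/CO[Si](c1ccccc1)(c1ccccc1)C(C)(C)C | intermediate
14 | hydrazone of 13, (4E)-6-[(tert-butyldiphenylsilyl)oxy]-4-methylhex-4-enal hydrazone | NN=CCC/C(C)=C/CO[Si](c1ccccc1)(c1ccccc1)C(C)(C)C | intermediate (not isolated)
15 | tert-butyl{[(2E)-6,6-dibromo-3-methylhex-2-en-1-yl]oxy}diphenylsilane | BrC(Br)CC/C(C)=C/CO[Si](c1ccccc1)(c1ccccc1)C(C)(C)C | intermediate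
16 | (2Z,4aS)-2-{(4E)-6-[(tert-butyldiphenylsilyl)oxy]-4-methylhex-4-en-1-ylidene}-5,5,8a-trimethyloctahydro-2H-chromene (C8a epimers) | CC(C)(C)[Si](c1ccccc1)(c2ccccc2)OC/C=C(\C)CC/C=C3/CC[C@H]4C(C)(C)CCCC4(C)O3 | intermediate
17 | (1R,4aS,8aS)-1-{(3E)-5-[(tert-butyldiphenylsilyl)oxy]-3-methylpent-3-en-1-yl}-5,5,8a-trimethyloctahydronaphthalen-2(1H)-one | C1C[C@H]2C(C)(C)CCC[C@]2(C)[C@@H](CC/C(C)=C/CO[Si](c3ccccc3)(c3ccccc3)C(C)(C)C)C1=O | intermediate
18 | trimethylsilyl enol ether of 17 (C7=C8, labdane numbering) | C=1C[C@H]2C(C)(C)CCC[C@]2(C)[C@@H](CC/C(C)=C/CO[Si](c3ccccc3)(c3ccccc3)C(C)(C)C)C1O[Si](C)(C)C | intermediate (not isolated)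
19 | (1R,3R,4aS,8aS)-3-bromo-1-{(3E)-5-[(tert-butyldiphenylsilyl)oxy]-3-methylpent-3-en-1-yl}-5,5,8a-trimethyloctahydronaphthalen-2(1H)-one | Br[C@@H]1C[C@H]2C(C)(C)CCC[C@]2(C)[C@@H](CC/C(C)=C/CO[Si](c3ccccc3)(c3ccccc3)C(C)(C)C)C1=O | intermediate
20 | (2S,4R,4aS,8aS)-4-{(3E)-5-[(tert-butyldiphenylsilyl)oxy]-3-methylpent-3-en-1-yl}-4a,8,8-trimethyl-3-oxodecahydronaphthalen-2-yl acetate | CC(=O)O[C@H]1C[C@H]2C(C)(C)CCC[C@]2(C)[C@@H](CC/C(C)=C/CO[Si](c3ccccc3)(c3ccccc3)C(C)(C)C)C1=O | intermediate
21 | (2S,3R,4R,4aS,8aS)-4-{(3E)-5-[(tert-butyldiphenylsilyl)oxy]-3-methylpent-3-en-1-yl}-3-hydroxy-3,4a,8,8-tetramethyldecahydronaphthalen-2-yl acetate | CC(=O)O[C@H]1C[C@H]2C(C)(C)CCC[C@]2(C)[C@@H](CC/C(C)=C/CO[Si](c3ccccc3)(c3ccccc3)C(C)(C)C)[C@@]1(C)O | intermediate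
22 | (2S,3R,4R,4aS,8aS)-3-hydroxy-4-[(3E)-5-hydroxy-3-methylpent-3-en-1-yl]-3,4a,8,8-tetramethyldecahydronaphthalen-2-yl acetate | CC(=O)O[C@H]1C[C@H]2C(C)(C)CCC[C@]2(C)[C@@H](CC/C(C)=C/CO)[C@@]1(C)O | target

## Step count and least certain steps

Total step count: 14. Longest linear sequence: 11 (steps 1–5 and 9–14); the side-chain branch is steps 6–8.

Step 10 (key step, proposed new method). The most likely failure is proton loss from the tertiary cation inside the ion pair, or a 1,2-hydride shift from C5, faster than C–C bond formation, which would open the ring to an alkene instead of closing ring B. A second risk is collapse on the face from which the oxygen left, which would carry the cis fusion of one epimer of 16 into the product.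

Step 2. The most likely failure is poor facial discrimination for an α-tertiary centre flanked by a quaternary carbon, or erosion of the enantiomeric purity by enolisation of the product on the catalyst. The fallback replaces catalyst control in the C–C bond formation by dynamic kinetic resolution; it sets out from 1 and returns at 4. Enolate 2, made as in step 1, is trapped with allyl bromide to give racemic 3,3-dimethyl-2-(prop-2-en-1-yl)cyclohexan-1-one F1. Asymmetric ketone hydrogenation under base-mediated epimerisation (RuCl2[(S)-binap][(S,S)-dpen] or its antipode, KOtBu, iPrOH, H2), which leaves the terminal alkene alone, should give the cis alcohol (1R,2S)-3,3-dimethyl-2-(prop-2-en-1-yl)cyclohexan-1-ol F2. Dess–Martin oxidation under neutral conditions returns 4.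

Step 12. The most likely failure is loss of stereochemical fidelity through enolisation and epimerisation of the bromide before displacement, together with E2 elimination to the enone. The fallback introduces oxygen first and inverts it afterwards; it sets out from 17 and returns at 20. Kinetic enolisation (LDA) and hydroxylation with 2-(phenylsulfonyl)-3-phenyloxaziridine on the open α face gives (1R,3R,4aS,8aS)-1-{(3E)-5-[(tert-butyldiphenylsilyl)oxy]-3-methylpent-3-en-1-yl}-3-hydroxy-5,5,8a-trimethyloctahydronaphthalen-2(1H)-one F3. Mitsunobu esterification (AcOH, PPh3, DIAD) inverts C7 and returns 20.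

Step 13. The most likely failure is attack of the tertiary alkoxide on the neighbouring acetate, leading to acyl shift to O8 or loss of the acetate; partial attack of the reagent on the ester is also possible. The fallback accepts cleavage and reinstalls the ester; it sets out from 20 and returns at 21. Excess MeMgBr with CeCl3 adds to the ketone and removes the acetate, giving (2S,3R,4R,4aS,8aS)-4-{(3E)-5-[(tert-butyldiphenylsilyl)oxy]-3-methylpent-3-en-1-yl}-3,4a,8,8-tetramethyldecahydronaphthalene-2,3-diol F4. Acetylation (Ac2O, pyridine, 0 °C) of the equatorial secondary hydroxyl, which should leave the axial tertiary hydroxyl untouched, returns 21.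

## Further compounds

F1 | step 2 | racemic 3,3-dimethyl-2-(prop-2-en-1-yl)cyclohexan-1-one | C=CCC1C(C)(C)CCCC1=O
F2 | step 2 | (1R,2S)-3,3-dimethyl-2-(prop-2-en-1-yl)cyclohexan-1-ol | C=CC[C@H]1C(C)(C)CCC[C@H]1O
F3 | step 12 | (1R,3R,4aS,8aS)-1-{(3E)-5-[(tert-butyldiphenylsilyl)oxy]-3-methylpent-3-en-1-yl}-3-hydroxy-5,5,8a-trimethyloctahydronaphthalen-2(1H)-one | O[C@@H]1C[C@H]2C(C)(C)CCC[C@]2(C)[C@@H](CC/C(C)=C/CO[Si](c3ccccc3)(c3ccccc3)C(C)(C)C)C1=O
F4 | step 13 | (2S,3R,4R,4aS,8aS)-4-{(3E)-5-[(tert-butyldiphenylsilyl)oxy]-3-methylpent-3-en-1-yl}-3,4a,8,8-tetramethyldecahydronaphthalene-2,3-diol | O[C@H]1C[C@H]2C(C)(C)CCC[C@]2(C)[C@@H](CC/C(C)=C/CO[Si](c3ccccc3)(c3ccccc3)C(C)(C)C)[C@@]1(C)O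
A1 | alternative 1 | (2E,6E,10E)-geranylgeranyl acetate | CC(C)=CCC/C(C)=C/CC/C(C)=C/CC/C(C)=C/COC(C)=O
A2 | alternative 1 | (13E)-labda-7,13-dien-15-yl acetate | C=1C[C@H]2C(C)(C)CCC[C@]2(C)[C@@H](CC/C(C)=C/COC(C)=O)C1C
A3 | alternative 2 | (1E,8E)-10-[(tert-butyldiphenylsilyl)oxy]-8-methyl-1-(2,6,6-trimethylcyclohex-1-en-1-yl)deca-1,8-dien-3-one | CC1=C(/C=C/C(=O)CCC/C(C)=C/CO[Si](c2ccccc2)(c2ccccc2)C(C)(C)C)C(C)(C)CCC1
A4 | alternative 2 | racemic (13E)-15-[(tert-butyldiphenylsilyl)oxy]-17-norlabda-5,13-dien-8-one | C1C=C2C(C)(C)CCCC2(C)C(CC/C(C)=C/CO[Si](c3ccccc3)(c3ccccc3)C(C)(C)C)C1=O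
A5 | alternative 3 | 7,8-seco keto aldehyde, 2-[(1S,2S)-2-{(3R,6E)-8-[(tert-butyldiphenylsilyl)oxy]-6-methyl-2-oxooct-6-en-3-yl}-2,6,6-trimethylcyclohexyl]acetaldehyde | O=CC[C@H]1C(C)(C)CCC[C@]1(C)[C@@H](CC/C(C)=C/CO[Si](c2ccccc2)(c2ccccc2)C(C)(C)C)C(C)=O
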